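**Retrosynthetic overview**
1. Leprolomin (1) ← global hydrogenolysis of its tri-O-benzyl ether 2.
2. 2 ← diaryl ether C–O bond made last, by Pd-catalysed transient-imine-directed ortho C–H aryloxylation of ring-A ketone 3 with ring-B phenol 4 (proposed new method).
3. 3 ← cyclohexane-1,3-dione (5): C-methylation, enol ether, aromatisation (ring A becomes aromatic here), ortho-acetylation, benzylation.
4. 4 ← resorcinol (6) (ring B preformed): acetylation, C-methylation, O-differentiation, ketone-directed C–H hydroxylation, formylation/Baeyer–Villiger.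
5. Assumption: the target has no stereocentres (the diaryl ether axis is not configurationally defined), so no stereocontrol is needed.

**Fragment A (ring A)**

Step 1
Reactants: 5 cyclohexane-1,3-dione
Product: 7 2-methylcyclohexane-1,3-dione
Conditions: MeI, aq. NaOH, dioxane, reflux
Reagents that add atoms: iodomethane, CI
Why: C-alkylation of the stabilised 1,3-diketone enolate at C2 in aqueous base is a standard preparation.

Step 2
Reactants: 7 2-methylcyclohexane-1,3-dione
Product: 8 3-methoxy-2-methylcyclohex-2-en-1-one
Conditions: HC(OMe)3, MeOH, p-TsOH (cat.), rt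
Reagents that add atoms: methanol, CO (or trimethyl orthoformate, COC(OC)OC)
Why: Acid-catalysed vinylogous ester formation; the dione is symmetric, so one enol ether results and the two oxygens are now differentiated.

Step 3
Reactants: 8 3-methoxy-2-methylcyclohex-2-en-1-one
Product: 9 3-methoxy-2-methylphenol
Conditions: Pd(TFA)2 (5 mol %), 2-(dimethylamino)pyridine (10 mol %), p-TsOH (20 mol %), O2 (1 atm), DMSO, 80 °C
Reagents that add atoms: none
Why: Pd-catalysed aerobic dehydrogenation of a cyclohexenone (α-palladation, β-hydride elimination, tautomerisation) gives the phenol with the methyl ether retained.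

Step 4
Reactants: 9 3-methoxy-2-methylphenol
Product: 10 1-(2-hydroxy-4-methoxy-3-methylphenyl)ethan-1-one
Conditions: Ac2O, BF3·OEt2, 80 °C; then H2O
Reagents that add atoms: acetic anhydride, CC(=O)OC(C)=O
Why: Friedel–Crafts/Fries acylation under BF3 goes ortho to OH and para to OMe (both groups direct there, and the BF2 chelate favours the ortho-hydroxy ketone).

Step 5
Reactants: 10 1-(2-hydroxy-4-methoxy-3-methylphenyl)ethan-1-one
Product: 3 1-[2-(benzyloxy)-4-methoxy-3-methylphenyl]ethan-1-one
Conditions: BnBr, K2CO3, TBAI (cat.), DMF, 70 °C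
Reagents that add atoms: benzyl bromide, BrCc1ccccc1
Why: Williamson etherification of the chelated phenol (needs heat); it blocks O,N-chelation of Pd by the 2-OH in step 14 and leaves one ortho C–H on the ketone.

**Fragment B (ring B)**

Step 6
Reactants: 6 resorcinol
Product: 11 1-(2,4-dihydroxyphenyl)ethan-1-one
Conditions: AcOH, ZnCl2, 140 °C
Reagents that add atoms: acetic acid, CC(=O)O
Why: Nencki acylation of resorcinol at C4 (ortho/para to the two hydroxyls) is a classical preparation.

Step 7
Reactants: 11 1-(2,4-dihydroxyphenyl)ethan-1-one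
Product: 12 1-(2,4-dihydroxy-3-methylphenyl)ethan-1-one
Conditions: MeI (1.1 equiv), KOH, MeOH, 0 °C → reflux
Reagents that add atoms: iodomethane, CI
Why: Nuclear C-methylation of the resorcinol dianion occurs mainly at the carbon between the two oxygens; the yield is moderate and O-methyl and 5-methyl by-products are removed by crystallisation.

Step 8
Reactants: 12 1-(2,4-dihydroxy-3-methylphenyl)ethan-1-one
Product: 13 1-[4-(benzyloxy)-2-hydroxy-3-methylphenyl]ethan-1-one
Conditions: BnBr (1.05 equiv), K2CO3, acetone, reflux
Reagents that add atoms: benzyl bromide, BrCc1ccccc1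
Why: Williamson etherification is selective for the 4-OH because the 2-OH is hydrogen-bonded to the carbonyl.

Step 9
Reactants: 13 1-[4-(benzyloxy)-2-hydroxy-3-methylphenyl]ethan-1-one
Product: 14 1-[4-(benzyloxy)-2-methoxy-3-methylphenyl]ethan-1-one
Conditions: MeI (excess), K2CO3, DMF, 60 °C
Reagents that add atoms: iodomethane, CI
Why: Forcing Williamson methylation of the remaining chelated phenol fixes the ring-B methoxy between acetyl and methyl.

Step 10
Reactants: 14 1-[4-(benzyloxy)-2-methoxy-3-methylphenyl]ethan-1-one
Product: 15 1-[4-(benzyloxy)-6-hydroxy-2-methoxy-3-methylphenyl]ethan-1-one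
Conditions: Pd(OAc)2 (10 mol %), PhI(OCOCF3)2 (2 equiv), DCE, 80 °C; then NaHCO3, MeOH
Reagents that add atoms: [bis(trifluoroacetoxy)iodo]benzene, FC(F)(F)C(=O)OI(OC(=O)C(F)(F)F)c1ccccc1 (supplies O via the aryl trifluoroacetate)
Why: Known ketone-directed Pd(II)/Pd(IV) ortho C–H oxygenation; the carbonyl directs palladation to C6, the only ortho C–H, and the trifluoroacetate is cleaved on work-up.

Step 11
Reactants: 15 1-[4-(benzyloxy)-6-hydroxy-2-methoxy-3-methylphenyl]ethan-1-one
Product: 16 1-[4,6-bis(benzyloxy)-2-methoxy-3-methylphenyl]ethan-1-one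
Conditions: BnBr, K2CO3, TBAI (cat.), DMF, 70 °C
Reagents that add atoms: benzyl bromide, BrCc1ccccc1
Why: Williamson benzylation of the new chelated phenol; it also re-benzylates any 4-OH freed in step 10.

Step 12
Reactants: 16 1-[4,6-bis(benzyloxy)-2-methoxy-3-methylphenyl]ethan-1-one
Product: 17 3-acetyl-2,6-bis(benzyloxy)-4-methoxy-5-methylbenzaldehyde
Conditions: POCl3, DMF, 0 → 50 °C; aq. NaOAc
Reagents that add atoms: N,N-dimethylformamide, CN(C)C=O (formyl carbon); water, O (carbonyl oxygen on hydrolysis)
Why: Vilsmeier–Haack formylation at the only remaining ring C–H, which is activated by two ortho benzyloxy groups and a para methoxy group.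

Step 13
Reactants: 17 3-acetyl-2,6-bis(benzyloxy)-4-methoxy-5-methylbenzaldehyde
Product: 4 1-[2,4-bis(benzyloxy)-3-hydroxy-6-methoxy-5-methylphenyl]ethan-1-one
Conditions: mCPBA (1.2 equiv), NaHCO3, CH2Cl2, 0 °C → rt; then K2CO3, MeOH, rt (N2)
Reagents that add atoms: m-chloroperoxybenzoic acid, OOC(=O)c1cccc(Cl)c1
Why: Baeyer–Villiger (Dakin-type) oxidation of the electron-rich 2,6-dialkoxybenzaldehyde gives the aryl formate faster than the hindered methyl ketone reacts; methanolysis frees the phenol flanked by two benzyl ethers.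

**Union and deprotection**

Step 14
Reactants: 3 1-[2-(benzyloxy)-4-methoxy-3-methylphenyl]ethan-1-one (2 equiv); 4 1-[2,4-bis(benzyloxy)-3-hydroxy-6-methoxy-5-methylphenyl]ethan-1-one (1 equiv)
Product: 2 1-[3-[2-acetyl-3-(benzyloxy)-5-methoxy-4-methylphenoxy]-2,4-bis(benzyloxy)-6-methoxy-5-methylphenyl]ethan-1-one
Conditions: Pd(OAc)2 (10 mol %), glycine (40 mol %), 1-fluoro-2,4,6-trimethylpyridinium triflate (1.5 equiv), PhCl/HFIP (10:1), 90 °C, N2
Reagents that add atoms: none
Why: Proposed new method: glycine condenses reversibly with the ketone of 3 (the ketone of 4 is di-ortho-substituted and has no ortho C–H) to give an N,O-bidentate imine that directs carboxylate-assisted palladation of the single ortho C–H (C6); the N-fluoropyridinium salt oxidises the palladacycle to Pd(IV), phenol 4 (no ring C–H, so it can act only as an O-nucleophile) displaces fluoride, C(aryl)–O reductive elimination forms the diaryl ether and imine hydrolysis returns glycine; no stereocentre is formed; the closest known reactions are Pd/transient-directing-group ortho C–H arylation of aryl ketones, Pd(II)/Pd(IV) ortho C–H hydroxylation/alkoxylation of benzaldehydes with F+ oxidants, and Cu-mediated directed C–H aryloxylation with phenols.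

Step 15
Reactants: 2 tri-O-benzyl-leprolomin
Product: 1 leprolomin
Conditions: H2 (1 atm), 10 % Pd/C, EtOAc–MeOH, rt
Reagents that add atoms: none
Why: Hydrogenolysis removes the three benzyl ethers while the hindered, hydrogen-bonded aryl ketones, the methyl ethers and the diaryl ether survive mild conditions.

**Compound list**
1 | leprolomin, 1-[3-(2-acetyl-3-hydroxy-5-methoxy-4-methylphenoxy)-2,4-dihydroxy-6-methoxy-5-methylphenyl]ethan-1-one | COc1cc(Oc2c(O)c(C)c(OC)c(C(C)=O)c2O)c(C(C)=O)c(O)c1C | target
2 | 1-[3-[2-acetyl-3-(benzyloxy)-5-methoxy-4-methylphenoxy]-2,4-bis(benzyloxy)-6-methoxy-5-methylphenyl]ethan-1-one | COc1cc(Oc2c(OCc3ccccc3)c(C)c(OC)c(C(C)=O)c2OCc4ccccc4)c(C(C)=O)c(OCc5ccccc5)c1C | intermediate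
3 | 1-[2-(benzyloxy)-4-methoxy-3-methylphenyl]ethan-1-one | COc1ccc(C(C)=O)c(OCc2ccccc2)c1C | intermediate
4 | 1-[2,4-bis(benzyloxy)-3-hydroxy-6-methoxy-5-methylphenyl]ethan-1-one | CC(=O)c1c(OCc2ccccc2)c(O)c(OCc3ccccc3)c(C)c1OC | intermediate
5 | cyclohexane-1,3-dione | O=C1CCCC(=O)C1 | starting material
6 | resorcinol (benzene-1,3-diol) | Oc1cccc(O)c1 | starting material
7 | 2-methylcyclohexane-1,3-dione | CC1C(=O)CCCC1=O | intermediate
8 | 3-methoxy-2-methylcyclohex-2-en-1-one | COC1=C(C)C(=O)CCC1 | intermediate
9 | 3-methoxy-2-methylphenol | COc1cccc(O)c1C | intermediate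
10 | 1-(2-hydroxy-4-methoxy-3-methylphenyl)ethan-1-one | COc1ccc(C(C)=O)c(O)c1C | intermediate
11 | 1-(2,4-dihydroxyphenyl)ethan-1-one | CC(=O)c1ccc(O)cc1O | intermediate
12 | 1-(2,4-dihydroxy-3-methylphenyl)ethan-1-one | CC(=O)c1ccc(O)c(C)c1O | intermediate
13 | 1-[4-(benzyloxy)-2-hydroxy-3-methylphenyl]ethan-1-one | CC(=O)c1ccc(OCc2ccccc2)c(C)c1O | intermediate
14 | 1-[4-(benzyloxy)-2-methoxy-3-methylphenyl]ethan-1-one | CC(=O)c1ccc(OCc2ccccc2)c(C)c1OC | intermediate
15 | 1-[4-(benzyloxy)-6-hydroxy-2-methoxy-3-methylphenyl]ethan-1-one | CC(=O)c1c(O)cc(OCc2ccccc2)c(C)c1OC | intermediate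
16 | 1-[4,6-bis(benzyloxy)-2-methoxy-3-methylphenyl]ethan-1-one | CC(=O)c1c(OCc2ccccc2)cc(OCc3ccccc3)c(C)c1OC | intermediate
17 | 3-acetyl-2,6-bis(benzyloxy)-4-methoxy-5-methylbenzaldehyde | CC(=O)c1c(OCc2ccccc2)c(C=O)c(OCc3ccccc3)c(C)c1OC | intermediate

**Step count**
Total: 15 steps. Longest linear sequence: 10 steps (steps 6–15, resorcinol to leprolomin); the other branch is steps 1–5.

**Three steps most likely to fail**
- Step 14 (proposed new C–H aryloxylation; the electron-rich phenol 4 may be oxidised, or imine formation at the ortho-substituted ketone may be slow). Fallback with known chemistry: ortho-hydroxylate 3 under the step-10 conditions, convert the phenol to the aryl triflate (Tf2O, pyridine), and join it to 4 by Pd-catalysed C–O cross-coupling (Pd2(dba)3, tBuXPhos, K3PO4, toluene, 100 °C).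
- Step 10 (the iodine(III) oxidant may attack the electron-rich C5–H or cleave the benzyl ether). Fallback: install the third oxygen before the acetyl group. Resorcinol is converted to 2,6-bis(methoxymethoxy)toluene (MOMCl; n-BuLi/MeI), then sterically controlled Ir-catalysed C–H borylation/oxidation para to the methyl, BF3/AcOH acylation with MOM loss to 2,4,6-trihydroxy-3-methylacetophenone, 4,6-di-O-benzylation and 2-O-methylation give 16.
- Step 12 (formylation at a position flanked by two benzyloxy groups, with possible Vilsmeier attack on the methyl ketone). Fallback: iodinate 16 at C5 with NIS and convert the aryl iodide directly to phenol 4 by Pd-catalysed hydroxylation (hydroxide or benzaldoxime surrogate), bypassing 17 and step 13.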